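# Total synthesis proposal for CNP0301380.1 (compound 17)

Atom labels C1–C10 follow daucane numbering and are defined in the first section. Plain numbers 1–17 are compounds.

## Analysis of the target

- **Skeleton.** Target 17 is a daucane. Ring A is a cyclopentane (C1–C2–C3–C4–C5). It is fused through the C1–C5 bond to ring B, a cycloheptenone (C1–C5–C6–C7–C8–C9–C10).
- **Substituents.** C1 is quaternary and carries a methyl group. C4 carries a hydroxyl and an isopropyl group. C6 carries the 4-methoxybenzoate, and C8 carries a methyl group. The enone is C8=C9–C10=O.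
- **Configuration.** Decoding the SMILES gives (1S,4R,5R,6S), a cis ring fusion. C1–CH3, C5–H, C6–H and C4–OH lie on one face, called the top face here. C10, C6, the isopropyl group and the ester oxygen lie on the bottom face.
- **Stereocenters.** The four centres are contiguous (C1–C5–C4 and C5–C6), and two of them are fully substituted.
- **The awkward relation is C4/C5.** The isopropyl group is cis to C6, on the more crowded face. Bringing the isopropyl carbon, or C5 as an enolate, to a C4 carbonyl of the bicycle gives the other epimer. Oxygen must reach C4 from the top face, trans to the C5–C6 bond.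
- **Sensitive groups.** C7–H is vinylogously acidic, so the C6 ester can be lost by elimination. The tertiary alcohol ionises in acid. A C6 ketone next to the C4 carbinol would be a retro-aldol system.
- **Feature exploited.** The plan uses the array C6(O)–C5(H)–C4(O). Once the C4 hydroxyl is traced back to a C3=C4 alkene, C6(OH)–C5–C4=C3 is a homoallylic alcohol. That is the retron of a carbonyl-ene reaction between a C6 aldehyde and a C4=C5 alkene of ring A. The neighbouring C1 carries no hydrogen, so only this one ene mode exists.
- **Main difficulty.** The seven-membered ring must be closed next to the quaternary carbon while three further centres are controlled from C1 alone.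

## Retrosynthetic reasoning

**17 ⇒ 16 (C8=C9 unsaturation, no skeletal bond cut).** The enone is introduced last for two reasons. It makes C7–H acidic and the ester labile, and it would not survive a radical hydration. C10 is flanked by the quaternary C1, so dehydrogenation can only go towards C9. The uncontrolled C8 centre of all earlier compounds disappears here.

**16 ⇒ 14 (C4–O bond).** Oxygen must be delivered to C4 from the top face. A trisubstituted C3=C4 alkene in the cis-fused bicycle offers exactly this. The allylic C5 carries H on top and C6 with its bulky ester below. The forward reaction is a Markovnikov hydration by hydrogen-atom transfer. It needs no acid and leaves ketone and ester alone.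

**14 ⇒ 12 + 13 (ester C–O bond).** Compound 12 has a single hydroxyl group, so no protecting group is needed. The aroyl group also adds to the facial bias used in the next step.

**12 ⇒ 11 (C5–C6 bond, key step).** Cutting here opens ring B and removes C5 and C6 as stereocenters. It leaves a monocyclic keto aldehyde with one defined centre (C1). No other cut of ring B removes stereocenters. The forward ene reaction must close a seven-membered ring, force the cis fusion and fix C6. It must also move the ring A alkene from C4=C5 to C3=C4, where the following hydration needs it.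

**11 ⇒ 10 (C6–C7 bond).** The aldehyde carbon is added to a 1,1-disubstituted alkene by hydroformylation. The sensitive aldehyde therefore appears only one step before it is used. The chain then comes from a four-carbon allyl unit.

**10 ⇒ 8 + 9, and 8 ⇒ 6 + 7 (C9–C10 bond).** This is acyl substitution at the neopentyl carbonyl through the N-methoxy-N-methyl amide, which stops at the ketone stage.

**6 ⇒ 4 + 5, and 4 ⇒ 1 + 2 (C4–isopropyl and C1–CH3 bonds).** The quaternary C1 is set by a catalytic enantioselective conjugate addition of 2 to the achiral keto ester 1. The enolate formed points only towards C5. Trapping it as triflate 4 fixes the C4=C5 alkene regiochemistry, which the free ketone could not provide. Cross-coupling with 5 then installs the isopropyl group.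

## Alternatives that were turned down

**Alternative 1: ring-closing metathesis at C8=C9 (the textbook route).**
- The forward key step treats diene A1, which carries an acryloyl group on C1 and a methallyl carbinol ester on C5, with the second-generation Grubbs catalyst.
- The key step forms only an alkene. All four stereocenters, including the quaternary C1 and the contra-steric C4/C5 pair, must first be built one by one on a crowded cyclopentane.
- The metathesis joins an electron-poor neopentyl enone to a 1,1-disubstituted alkene, a slow pairing.
- The precursor is as complex as the product, so the step count ends up well above that of the chosen route.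

**Alternative 2: intramolecular aldol closure of ring A at C4–C5.**
- The forward key step uses the C5 enolate of triketone A2 to attack the isopropyl ketone of the side chain.
- The cis fusion would be secured.
- At C4, both the metal-bridged transition state and the steric preference place the carbonyl oxygen next to C6 and the isopropyl group outward. The reaction therefore leads to the C4 epimer A3.
- The aldol is reversible, so equilibration favours the same isomer.
- Enolisation of the C6 ketone towards C7 competes with enolisation towards the neopentyl C5.

**Alternative 3: strain release, forming C1–C10 and C5–C6 together.**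
- The forward key step is an enone–alkene [2+2] photocycloaddition of A4 with A5 to give cyclobutane A6. Glycol cleavage of the central C6–C10 bond then gives trione A7.
- This is short and forms both bonds of ring B at once.
- Both partners are achiral, and nothing in the step controls the absolute configuration.
- In A7, C5 lies between two ketones and loses its configuration.
- An isopropyl nucleophile would attack the C4 ketone of A6 or A7 from the top face and give the wrong C4 epimer. Several further steps would be needed to reach the same alkene that the chosen key step delivers directly.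

Key step: step 6

Remark: the SMILES is read literally, that is as the cis-fused (1S,4R,5R,6S) diastereomer.

Remark: C8 in 11, 12, 14, 15 and 16 is formed without control and carried as a mixture of epimers (no descriptor in the SMILES); step 9 makes it sp2.

## Route

Step 1
Reactants: 1 methyl 3-oxocyclopent-1-ene-1-carboxylate; 2 dimethylzinc
Product: 4 methyl (1S)-1-methyl-3-[(trifluoromethanesulfonyl)oxy]cyclopent-2-ene-1-carboxylate, via methylzinc enolate 3 (not isolated)
Conditions: Me2Zn, (CuOTf)2·C6H6 (cat.), chiral bidentate N-heterocyclic carbene ligand (from its imidazolinium salt, cat.), t-BuOMe, −30 °C; then Tf2O, −30 → 0 °C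
Reagents that add atoms: trifluoromethanesulfonic anhydride, O=S(=O)(OS(=O)(=O)C(F)(F)F)C(F)(F)F
Why: Copper–carbene-catalysed enantioselective conjugate addition of a dialkylzinc to a cyclic γ-keto-α,β-unsaturated ester; methyl adds β to the ketone at the ester-bearing carbon and the ligand enantiomer is chosen to give (S) at C1. Enolate 3 exists only towards C5, and O-sulfonylation freezes this regiochemistry as the C4=C5 alkene.

Step 2
Reactants: 4 methyl (1S)-1-methyl-3-[(trifluoromethanesulfonyl)oxy]cyclopent-2-ene-1-carboxylate; 5 isopropylmagnesium chloride
Product: 6 methyl (1S)-1-methyl-3-(propan-2-yl)cyclopent-2-ene-1-carboxylate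
Conditions: i-PrMgCl, Fe(acac)3 (cat.), THF/NMP, −30 °C
Reagents that add atoms: none
Why: Iron-catalysed Kumada-type cross-coupling of an alkenyl triflate with a secondary alkyl Grignard reagent, which at this temperature should be much faster than attack on the hindered ester. C1 is not touched.

Step 3
Reactants: 6 methyl (1S)-1-methyl-3-(propan-2-yl)cyclopent-2-ene-1-carboxylate; 7 N,O-dimethylhydroxylamine hydrochloride
Product: 8 (1S)-N-methoxy-N,1-dimethyl-3-(propan-2-yl)cyclopent-2-ene-1-carboxamide
Conditions: MeNH(OMe)·HCl, i-PrMgCl (base), THF, −20 °C → rt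
Reagents that add atoms: none
Why: Aminolysis of a methyl ester by the magnesium amide (Weinreb amide formation); the small nucleophile should still reach the neopentyl carbonyl group, and the alkene and C1 are inert.

Step 4
Reactants: 8 (1S)-N-methoxy-N,1-dimethyl-3-(propan-2-yl)cyclopent-2-ene-1-carboxamide; 9 2-methylallylmagnesium chloride
Product: 10 3-methyl-1-[(1S)-1-methyl-3-(propan-2-yl)cyclopent-2-en-1-yl]but-3-en-1-one
Conditions: 2-methylallylmagnesium chloride, THF, −78 → −20 °C; cold aq NH4Cl
Reagents that add atoms: none
Why: Weinreb ketone synthesis; the chelated adduct collapses only on work-up, so a second addition is excluded. The cold, nearly neutral quench should keep the new alkene out of conjugation.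

Step 5
Reactants: 10 3-methyl-1-[(1S)-1-methyl-3-(propan-2-yl)cyclopent-2-en-1-yl]but-3-en-1-one
Product: 11 3-methyl-5-[(1S)-1-methyl-3-(propan-2-yl)cyclopent-2-en-1-yl]-5-oxopentanal (C8 epimers)
Conditions: Rh(acac)(CO)2 (cat.), P(O-2,4-t-Bu2C6H3)3 (cat.), CO/H2 (1:1, 20 bar), toluene, 70 °C
Reagents that add atoms: carbon monoxide, [C-]#[O+]
Why: Rhodium-catalysed hydroformylation; a 1,1-disubstituted alkene takes the formyl group at its terminal carbon (Keulemans rule), and the trisubstituted ring alkene is too hindered to react. The new C8 centre is formed without control and is erased in step 9.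

Step 6
Reactants: 11 3-methyl-5-[(1S)-1-methyl-3-(propan-2-yl)cyclopent-2-en-1-yl]-5-oxopentanal (C8 epimers)
Product: 12 (3aS,8S,8aR)-8-hydroxy-3a,6-dimethyl-1-(propan-2-yl)-3,3a,5,6,7,8-hexahydroazulen-4(8aH)-one (cis-fused; C6–OH on the bottom face; C3=C4 alkene)
Conditions: Me2AlCl (2.2 equiv), CH2Cl2 (high dilution), −78 → 0 °C; aq HCl
Reagents that add atoms: none
Why: Lewis-acid-promoted intramolecular carbonyl-ene reaction of type 1 (the tether ends on the alkene carbon that is attacked), the reaction type that converts unsaturated aldehydes into cyclic homoallylic alcohols. Me2AlCl activates the aldehyde (the second equivalent is bound by the neopentyl ketone, which has no ene partner within reach), C5 attacks C6, the bottom-face hydrogen of C3 passes to oxygen through a six-centre transition state, and the alkene moves to C3=C4. Ring B is closed by the C5–C6 bond in a 7-exo-trig sense, C4 staying outside the new ring. C5 is controlled by C1: the tether hangs from the bottom face of C1 and its four chain atoms cannot reach the top face of the adjacent carbon, so C6 bonds from below, H5 is pushed to the top face and the fusion is cis. C6 is controlled by the cyclic transition state: the carbonyl oxygen must lie under ring A next to C3–H while C7 must point back towards C10, which leaves H6 outward and gives (6S). Regioselectivity is secured by the substrate: attack at C4 would need an allylic hydrogen on C1, which has none, and of the two donors on C4 the ring C3–H is aligned with the π system whereas the isopropyl methine becomes aligned only in a rotamer with severe A1,3 strain. Me2AlCl also removes the transferred proton as methane, so the acid-labile product does not meet a strong acid, and high dilution disfavours intermolecular reaction.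

Step 7
Reactants: 12 (3aS,8S,8aR)-8-hydroxy-3a,6-dimethyl-1-(propan-2-yl)-3,3a,5,6,7,8-hexahydroazulen-4(8aH)-one; 13 4-methoxybenzoyl chloride
Product: 14 (3aS,8S,8aR)-3a,6-dimethyl-4-oxo-1-(propan-2-yl)-3,3a,4,5,6,7,8,8a-octahydroazulen-8-yl 4-methoxybenzoate
Conditions: 4-MeOC6H4COCl, Et3N, DMAP (cat.), CH2Cl2, 0 °C → rt
Reagents that add atoms: none
Why: DMAP-catalysed acylation of the only hydroxyl group, with retention at C6. The aroyl group then shields the bottom face of ring A.

Step 8
Reactants: 14 (3aS,8S,8aR)-3a,6-dimethyl-4-oxo-1-(propan-2-yl)-3,3a,4,5,6,7,8,8a-octahydroazulen-8-yl 4-methoxybenzoate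
Product: 16 (1R,3aS,8S,8aR)-1-hydroxy-3a,6-dimethyl-4-oxo-1-(propan-2-yl)decahydroazulen-8-yl 4-methoxybenzoate, via tertiary hydroperoxide 15 (not isolated)
Conditions: Mn(dpm)3 (cat.), PhSiH3, O2 (1 atm), i-PrOH/CH2Cl2, 0 °C; then PPh3
Reagents that add atoms: dioxygen, O=O
Why: Mukaiyama hydration; hydrogen-atom transfer to C3 gives the tertiary C4 radical (Markovnikov). Dioxygen should be captured on the top face, trans to the vicinal C5–C6 bond and its ester, which sets (4R) with the isopropyl group pushed to the bottom face; PPh3 reduces 15. Saturated ketone and ester are inert, and no acid or base is present.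

Step 9
Reactants: 16 (1R,3aS,8S,8aR)-1-hydroxy-3a,6-dimethyl-4-oxo-1-(propan-2-yl)decahydroazulen-8-yl 4-methoxybenzoate
Product: 17 (1R,3aS,8S,8aR)-1-hydroxy-3a,6-dimethyl-4-oxo-1-(propan-2-yl)-1,2,3,3a,4,7,8,8a-octahydroazulen-8-yl 4-methoxybenzoate (target)
Conditions: IBX (1.5 equiv), DMSO, 65 °C
Reagents that add atoms: none
Why: IBX dehydrogenation of a ketone through its enol; C10 has α-hydrogens only at C9 because C1 is quaternary, so only the C8=C9 enone can form and both C8 epimers converge. The tertiary alcohol cannot be oxidised, and the medium is free of base, which protects the C6 ester.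

## Compound list

1 | methyl 3-oxocyclopent-1-ene-1-carboxylate | COC(=O)C1=CC(=O)CC1 | starting material
2 | dimethylzinc | C[Zn]C | starting material
3 | methylzinc enolate of methyl (1S)-1-methyl-3-oxocyclopentane-1-carboxylate (enolised towards C5) | COC(=O)[C@@]1(C)CCC(O[Zn]C)=C1 | intermediate
4 | methyl (1S)-1-methyl-3-[(trifluoromethanesulfonyl)oxy]cyclopent-2-ene-1-carboxylate | COC(=O)[C@@]1(C)CCC(OS(=O)(=O)C(F)(F)F)=C1 | intermediate
5 | isopropylmagnesium chloride | CC(C)[Mg]Cl | starting material
6 | methyl (1S)-1-methyl-3-(propan-2-yl)cyclopent-2-ene-1-carboxylate | COC(=O)[C@@]1(C)CCC(C(C)C)=C1 | intermediate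
7 | N,O-dimethylhydroxylamine hydrochloride | CNOC.Cl | starting material
8 | (1S)-N-methoxy-N,1-dimethyl-3-(propan-2-yl)cyclopent-2-ene-1-carboxamide | CON(C)C(=O)[C@@]1(C)CCC(C(C)C)=C1 | intermediate
9 | 2-methylallylmagnesium chloride | CC(=C)C[Mg]Cl | starting material
10 | 3-methyl-1-[(1S)-1-methyl-3-(propan-2-yl)cyclopent-2-en-1-yl]but-3-en-1-one | C=C(C)CC(=O)[C@@]1(C)CCC(C(C)C)=C1 | intermediate
11 | 3-methyl-5-[(1S)-1-methyl-3-(propan-2-yl)cyclopent-2-en-1-yl]-5-oxopentanal (C8 epimers) | O=CCC(C)CC(=O)[C@@]1(C)CCC(C(C)C)=C1 | intermediate
12 | (3aS,8S,8aR)-8-hydroxy-3a,6-dimethyl-1-(propan-2-yl)-3,3a,5,6,7,8-hexahydroazulen-4(8aH)-one (C8 epimers) | O[C@H]1CC(C)CC(=O)[C@@]2(C)CC=C(C(C)C)[C@@H]12 | intermediate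
13 | 4-methoxybenzoyl chloride | COc1ccc(C(=O)Cl)cc1 | starting material
14 | (3aS,8S,8aR)-3a,6-dimethyl-4-oxo-1-(propan-2-yl)-3,3a,4,5,6,7,8,8a-octahydroazulen-8-yl 4-methoxybenzoate (C8 epimers) | COc1ccc(C(=O)O[C@H]2CC(C)CC(=O)[C@@]3(C)CC=C(C(C)C)[C@@H]23)cc1 | intermediate
15 | (1R,3aS,8S,8aR)-1-hydroperoxy-3a,6-dimethyl-4-oxo-1-(propan-2-yl)decahydroazulen-8-yl 4-methoxybenzoate (C8 epimers) | COc1ccc(C(=O)O[C@H]2CC(C)CC(=O)[C@@]3(C)CC[C@@](OO)(C(C)C)[C@@H]23)cc1 | intermediate
16 | (1R,3aS,8S,8aR)-1-hydroxy-3a,6-dimethyl-4-oxo-1-(propan-2-yl)decahydroazulen-8-yl 4-methoxybenzoate (C8 epimers) | COc1ccc(C(=O)O[C@H]2CC(C)CC(=O)[C@@]3(C)CC[C@@](O)(C(C)C)[C@@H]23)cc1 | intermediate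
17 | (1R,3aS,8S,8aR)-1-hydroxy-3a,6-dimethyl-4-oxo-1-(propan-2-yl)-1,2,3,3a,4,7,8,8a-octahydroazulen-8-yl 4-methoxybenzoate | COc1ccc(C(=O)O[C@H]2CC(C)=CC(=O)[C@@]3(C)CC[C@@](O)(C(C)C)[C@@H]23)cc1 | target

## Step count and least certain steps

Total step count: 9. Longest linear sequence: 9 (1 → 17).

**Step 6 (key step).**
- The most likely failure is entropic. Closure of a seven-membered ring is slower than that of a six-membered one, so intermolecular ene or aldol-type oligomerisation of the complexed aldehyde may win.
- A second failure mode is a drift from the concerted to a stepwise cationic pathway. That would allow chloride capture at C4 and remove the geometric control of C6.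
- The fallback replaces the pericyclic closure by a cationic acylation and sets C6 by reduction. It sets out from 11.
- Oxidation with NaClO2/NaH2PO4/2-methylbut-2-ene gives carboxylic acid F1.
- Trifluoroacetic anhydride converts F1 into mixed anhydride F2. This is a much stronger electrophile. It acylates C5 from the bottom face with loss of the C3 proton and gives β,γ-unsaturated diketone F3.
- LiBH(s-Bu)3 at −78 °C reduces the less hindered C6 ketone from the side of H5. The route is rejoined at 12.

**Step 8.**
- Capture of dioxygen by the planar C4 radical may show poor facial selectivity, because C1–CH3 also lies on the top face. Simple reduction of the radical to the alkane may also compete.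
- The fallback delivers oxygen by a stereospecific polar sequence. It sets out from 14.
- mCPBA epoxidises the C3=C4 alkene on the top face to give epoxide F4.
- Phenylselenide, made from (PhSe)2 and NaBH4, opens F4 at the less substituted C3 to give hydroxy selenide F5.
- Bu3SnH/AIBN removes selenium. The route is rejoined at 16.

**Step 5.**
- The rhodium hydride may isomerise the β,γ-unsaturated ketone into conjugation before carbonylation, and the conjugated enone does not hydroformylate at the required carbon.
- The fallback builds the same chain by forming C8–C9 instead of C6–C7. It sets out from 8.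
- MeMgBr gives methyl ketone F6.
- Me3SiOTf/Et3N gives silyl enol ether F7.
- A Mukaiyama–Michael addition of F7 to (E)-but-2-enal under iminium catalysis rejoins the route at 11.

**Step 9.**
- At 65 °C the freshly formed enone may enolise towards C7. That would lead to loss of the C6 ester or to a second dehydrogenation.
- The fallback creates the alkene by a low-temperature syn elimination. It sets out from 16.
- LiN(i-Pr)2 (2.2 equiv, −78 °C) followed by PhSeCl gives α-phenylselanyl ketone F8.
- H2O2 at 0 °C gives selenoxide F9. Its only β-hydrogen is on C8, so it collapses to 17.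

**Step 1.**
- The flat five-membered acceptor may give an enantiomeric purity below what is needed. All later intermediates are expected to be oils, so no later step would improve it.
- The fallback adds a classical enrichment and replaces step 3. It sets out from 6.
- LiOH gives carboxylic acid F10.
- Its salt F11 with 1-phenylethylamine (one enantiomer, whichever proves on trial to crystallise with the (1S) acid) is recrystallised and acidified back to F10.
- Coupling with 7 (carbonyldiimidazole, Et3N) rejoins the route at 8.

## Further compounds

F1 | step 6 | 3-methyl-5-[(1S)-1-methyl-3-(propan-2-yl)cyclopent-2-en-1-yl]-5-oxopentanoic acid | OC(=O)CC(C)CC(=O)[C@@]1(C)CCC(C(C)C)=C1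
F2 | step 6 | mixed anhydride of F1 with trifluoroacetic acid | O=C(CC(C)CC(=O)[C@@]1(C)CCC(C(C)C)=C1)OC(=O)C(F)(F)F
F3 | step 6 | (3aS,8aR)-3a,6-dimethyl-1-(propan-2-yl)-3,3a,5,6,7,8a-hexahydroazulene-4,8-dione | O=C1CC(C)CC(=O)[C@@]2(C)CC=C(C(C)C)[C@@H]12
F4 | step 8 | top-face C3–C4 epoxide of 14 | COc1ccc(C(=O)O[C@H]2CC(C)CC(=O)[C@@]3(C)C[C@@H]4O[C@]4(C(C)C)[C@@H]23)cc1
F5 | step 8 | C3-phenylselanyl C4-hydroxy derivative (selenium on the bottom face) | COc1ccc(C(=O)O[C@H]2CC(C)CC(=O)[C@@]3(C)C[C@@H]([Se]c4ccccc4)[C@@](O)(C(C)C)[C@@H]23)cc1
F6 | step 5 | 1-[(1S)-1-methyl-3-(propan-2-yl)cyclopent-2-en-1-yl]ethan-1-one | CC(=O)[C@@]1(C)CCC(C(C)C)=C1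
F7 | step 5 | trimethyl({1-[(1S)-1-methyl-3-(propan-2-yl)cyclopent-2-en-1-yl]ethenyl}oxy)silane | C=C(O[Si](C)(C)C)[C@@]1(C)CCC(C(C)C)=C1
F8 | step 9 | C9-phenylselanyl derivative of 16 | COc1ccc(C(=O)O[C@H]2CC(C)C([Se]c3ccccc3)C(=O)[C@@]3(C)CC[C@@](O)(C(C)C)[C@@H]23)cc1
F9 | step 9 | selenoxide of F8 | COc1ccc(C(=O)O[C@H]2CC(C)C([Se](=O)c3ccccc3)C(=O)[C@@]3(C)CC[C@@](O)(C(C)C)[C@@H]23)cc1
F10 | step 1 | (1S)-1-methyl-3-(propan-2-yl)cyclopent-2-ene-1-carboxylic acid | OC(=O)[C@@]1(C)CCC(C(C)C)=C1
F11 | step 1 | 1-phenylethylammonium salt of F10 (amine stereochemistry not shown) | [O-]C(=O)[C@@]1(C)CCC(C(C)C)=C1.CC([NH3+])c1ccccc1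
A1 | alternative 1 | metathesis precursor with acryloyl group on C1 and methallyl carbinol 4-methoxybenzoate on C5 | C=CC(=O)[C@@]1(C)CC[C@@](O)(C(C)C)[C@H]1[C@H](CC(C)=C)OC(=O)c1ccc(OC)cc1
A2 | alternative 2 | 2,6-dimethyl-2-(4-methyl-3-oxopentyl)cycloheptane-1,4-dione, (S) at the quaternary carbon | CC(C)C(=O)CC[C@@]1(C)CC(=O)CC(C)CC1=O
A3 | alternative 2 | aldol product with C4–OH cis to C6 (C4 epimer of the required series) | O=C1CC(C)CC(=O)[C@@]2(C)CC[C@](O)(C(C)C)[C@@H]12
A4 | alternative 3 | 3-methylcyclopent-2-en-1-one | CC1=CC(=O)CC1
A5 | alternative 3 | 4-methyl-1,2-bis(trimethylsilyloxy)cyclopent-1-ene | CC1CC(O[Si](C)(C)C)=C(O[Si](C)(C)C)C1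
A6 | alternative 3 | cis-anti-cis cyclobutane photoadduct (one enantiomer of the racemate drawn) | O=C1CC[C@@]2(C)[C@@H]1[C@]1(O[Si](C)(C)C)CC(C)C[C@]21O[Si](C)(C)C
A7 | alternative 3 | 3a,6-dimethyloctahydroazulene-1,4,8-trione (one enantiomer of the racemate drawn) | O=C1CC(C)CC(=O)[C@@]2(C)CCC(=O)[C@@H]12
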